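| flask | substrate | reagent in the second phase | remark | time | volume of the second phase over the first |
|---|---|---|---|---|---|
| blue | 0.59 M | 0.80 equiv | the very flask that is asked about, followed so far |  |  |
| flask | 0.59 M | 0.800 equiv |  | 15 h | 0.25 |

blue run (percent of the substrate charged)

| time / h | target / % |
|---|---|
| 1.00 | 24.7 |
| 2.00 | 27.2 |
| 3.00 | 24.1 |
| 4.00 | 22.3 |
| 5.00 | 21.6 |
| 6.00 | 20.6 |
| 8.00 | 20.5 |

(each reading ± 1 percentage point)

- autumn: doubling the amount of reagent in the second phase, all else as stated
- winter: doubling the transfer coefficient of the reagent in the second phase, all else as stated

- how much target there is at 15 h, in percent of the substrate charged
- the change that raises the amount of target at 15 h, in percent of the substrate charged most ("none" if none brings more than 2 percentage points) (autumn / winter / none)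
- amount of target at 15 h, in percent of the substrate charged, after autumn

- percentages count the substrate that a species holds: one side product or homo dimer counts as two
- in the second phase: reagent in the second phase; everything else is in the first
- charges count per volume of the first phase; a concentration in a rate is the amount of a species over the volume of its own phase; every rate counts per litre of the first phase
- the earlier runs were read with a standard deviation of 1 percentage point
- steps under discussion: reagent in the reaction phase <-> reagent in the second phase; substrate + reagent in the reaction phase -> target; reagent in the reaction phase + target -> over-reacted product; substrate + target -> side product; 2 substrate -> homo dimer; reagent in the reaction phase -> decomposed reagent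
- the earlier runs hold the two phases in the same ratio of volumes as the flask asked about

- Set the 0.800 equiv of reagent in the second phase beside the 27.2% of target at the highest reading of the blue run, which is the flask asked about, followed to 8.00 h. In the main step, substrate + reagent in the reaction phase -> target, one reagent makes one target, so I look to the other steps for the gap.
- I add the over-reaction, reagent in the reaction phase + target -> over-reacted product. It gives a fall after a peak, and the blue readings do fall to 20.5%, a drop of 6.7 percentage points against a scatter of 1 point.
- I add two substrate -> homo dimer. With c the substrate concentration, this rate goes as c squared. I suppose that transfer from the second phase is the rate-limiting step, so the route through the reagent follows the transfer, which at fixed equivalents goes as c.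
- The last blue reading gives 3.88 for the quantity I carry: the loss ratio W, charged substrate not held as target per part held as target. On my supposition, with equivalents and time held, I take W to grow in step with c, though that ratio of rates speaks of the homo dimer and W counts every loss.
- I leave the remaining steps out of the number. The flask has the blue charges, and I hold W unchanged from 8.00 h to 15 h, so my reckoning is 20.5% of target at 15 h.
- The forecast gives 20%, names winter as the best change, and gives 8% after autumn. Its ground for the tail is “A flat tail means the loss has stopped”.
- The flask gives 18.1%; winter is best, with a gain of 6 points, and autumn leaves 0.111%, so the forecast stands 7.9 points high there. At 0.625 h, reagent in the reaction phase is made 1.07 times as fast as it is used up. From the flask's own target, the loss ratio at 15 h is 4.52; my 3.88 is a reading at 8.00 h, with its scatter.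

    reagent in the reaction phase ⇌ reagent in the second phase, rate k1*([reagent in the reaction phase] - [reagent in the second phase]/K1) per volume of the first phase (partition coefficient = 0.490, kL = 0.140 h⁻¹)
    substrate + reagent in the reaction phase → target (k = 8.50 M⁻¹ h⁻¹)
    reagent in the reaction phase + target → over-reacted product (k = 3.90 M⁻¹ h⁻¹)
    substrate + target → side product (k = 0.450 M⁻¹ h⁻¹)
    2 substrate → homo dimer (k = 1.00 M⁻¹ h⁻¹)
    reagent in the reaction phase → decomposed reagent (k = 0.0690 h⁻¹)

- Take the neighbour with 1.5 M of substrate, equivalents and time held. Scaling W with c gives 9.86, hence 9.21% of target; the computed neighbour holds 3.21%.

The readings are simulated with constants of no real substance.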